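(All runs were generated by integration for substances that don't exist; noise was put on by code.)

The vessel was closed, stirred and isothermal. The reagent was charged into the second phase and the other species into the first, and the two earlier runs differed in their protic impurity.

in all of them: starting material 0.20 M
- green: reagent in the second phase 0.19 M; protic impurity 0.10 M; run made earlier
- amber: reagent in the second phase 0.19 M; protic impurity 0.40 M; run made earlier
- flask: reagent in the second phase 0.190 M; protic impurity 0.200 M; time 30 h; volume of the second phase over the first 1.0

- green (time / h: target / %): 1.33: 2.0; 2.00: 2.0; 3.00: 3.0; 5.00: 7.1; 8.00: 7.4; 12.0: 8.0; 20.0: 6.4
- amber (time / h: target / %): 1.00: 0; 3.00: 3.7; 5.00: 6.6; 8.00: 7.4; 10.0: 6.9; 15.0: 7.3; 20.0: 7.1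

(readings scatter by 0.5 percentage points)

- in the second phase: reagent in the second phase; everything else is in the first
- charges count per volume of the first phase; a concentration in a rate is the amount of a species over the volume of its own phase; every rate counts per litre of the first phase
- the earlier runs hold the two phases in the same ratio of volumes as the flask asked about

- Monday's: doubling the transfer coefficient of the reagent in the second phase, all else as stated
- Thursday's: doubling the amount of reagent in the second phase, all else as stated

1. how much target there is at 30 h, in percent of the starting material charged
2. the change that raises the amount of target at 30 h, in percent of the starting material charged most ("none" if none brings more than 2 percentage points) (Monday's / Thursday's / none)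
3. amount of target at 30 h, in percent of the starting material charged, after Monday's

From 5.00 h on, both runs stood level. I averaged the 9 readings from that time on, each with a scatter of 0.5 percentage points, and got 7.13%, which on 0.20 M of starting material is 0.0143 M. The impurity went from 0.10 M to 0.40 M and the level stayed, so I expected the same at 0.200 M.

That level was less than the 0.190 M of reagent charged, so I did not read it as reagent running out. I read it as a quasi-steady state, with target lost as fast as it was made. If starting material takes part in both the making and the loss, it cancels from the balance. So I carried the level concentration, [target] where making equals loss, in molar and not in percent; it should follow the reagent and ignore the starting-material charge.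

I therefore reckoned 7.13% for the flask at 30 h, and the same after Monday's, since the climb in the earlier runs ended near 5.00 h, earlier than that time. Thursday's should give 14.3%, a gain of 7.1 points against the 2 points required.

The forecast, with its own grounds but nearly my numbers, gave 7.2%, Thursday's and 7.3%, reading the flat stretch as “a reversible limit reached after transfer”.

The flask gave 6.25%, with 6.23% after Monday's; Thursday's gained 8.6 points and Monday's −0.015 points.

    starting material + target → side product (k = 0.0375 /M/min)
    starting material + protic impurity → quenched substrate (k = 5.98 × 10⁻⁴ /M/min)
    reagent in the reaction phase ⇌ reagent in the second phase, rate k3*([reagent in the reaction phase] - [reagent in the second phase]/K3) per volume of the first phase (partition coefficient = 0.420, kL = 0.00287 /min)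
    starting material + reagent in the reaction phase → target (k = 0.00565 /M/min)

In this flask the uptake had 86% of its turnover up to 30 h behind it at 6.00 h. Starting material went on reacting with target, half of that step's turnover up to 30 h done by 10.6 h, while starting material fell to 14.6% at 30.0 h. Target in this flask stood at 0.0125 M at 30 h, 0.876 of the 0.0143 M I had read as the level of the earlier runs, as reagent in the reaction phase slipped from 0.0888 M at 15.0 h to 0.0755 M at 30.0 h.

In the neighbouring flask with 0.050 M of starting material, 0.0143 M over that charge gives 28.6%. The computed result there was 27.5%.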